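**Plan**

1. Retrosynthesis: (i) the enone C=C next to the ether-bearing arene is cut (boron-templated aldol condensation) to aldehyde 17 and feruloylacetone 18; (ii) C9–C10 of the side chain is cut (alkenyl Grignard on a C9 ester); (iii) in the ring, C4–OH is taken back to C4=O, then C2=C3 (aldol condensation) and C1–C6 (Michael addition) are cut, giving aryloxyacetaldehyde 4 and enone 9.
2. Forward order: both arenes come from vanillin; the cyclohexene is the only ring made and is closed in one flask from 4 + 9 (step 7); then C4 reduction and inversion, side-chain enone, unmasking of the aryl aldehyde and attachment of the diketone arm.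
3. Enabling feature: with ring atoms C1 (CH–OAr), C2=C3(Me), C4 (CH–OH), C5 (CH2), C6 (CH–side chain), the unit C2=C3(Me)–C4(O) is a masked 2-methylcyclohex-2-enone whose γ-carbon C1 carries the aryloxy group. C2 and C4 are therefore a latent 1,5-dicarbonyl pair bridged by C1–C6–C5, which is an α-aryloxy aldehyde plus a β-substituted ethyl enone.
4. Stereochemistry: C7 from Rh-catalysed asymmetric hydrogenation of an itaconate half-ester; C6 and C1 from the amine-catalysed Michael addition (C1 is also epimerisable and funnels to trans); C4 from Luche reduction followed by Mitsunobu inversion.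

Key step: step 7

Remark on locants: C1–C6 are the ring atoms as defined in line 3; C7 is the side-chain CH(CH3), C8 the CH2, C9 the side-chain carbonyl carbon.
Assumption: the enamine of 4 adds to enone 9 with the same facial sense and syn topicity that (S)-diarylprolinol ethers show with nitroalkenes and simple enones.
Remark: the β-diketone is written in the keto or enol form as convenient; these are tautomers.

**Step 1**
Reactants: 1 vanillin
Product: 2 3-methoxy-4-(prop-2-en-1-yloxy)benzaldehyde
Conditions: allyl bromide, K2CO3, DMF, 50 °C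
Reagents that add atoms: allyl bromide, C=CCBr
Why: Williamson etherification of the acidic phenol is chemoselective and leaves the aldehyde untouched.

**Step 2**
Reactants: 2 3-methoxy-4-(prop-2-en-1-yloxy)benzaldehyde
Product: 3 2-[3-methoxy-4-(prop-2-en-1-yloxy)phenyl]-5,5-dimethyl-1,3-dioxane
Conditions: 2,2-dimethylpropane-1,3-diol, p-TsOH·H2O (2 mol %), toluene, reflux, Dean–Stark
Reagents that add atoms: 2,2-dimethylpropane-1,3-diol, OCC(C)(C)CO
Why: Acid-catalysed acetalisation with azeotropic removal of water masks the aryl aldehyde as a cyclic acetal that should survive the later amine/acid, Luche and Grignard conditions.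

**Step 3**
Reactants: 3 2-[3-methoxy-4-(prop-2-en-1-yloxy)phenyl]-5,5-dimethyl-1,3-dioxane
Product: 4 2-[4-(5,5-dimethyl-1,3-dioxan-2-yl)-2-methoxyphenoxy]acetaldehyde
Conditions: O3, CH2Cl2/MeOH, NaHCO3, −78 °C; then PPh3, −78 °C → rt
Reagents that add atoms: ozone, [O-][O+]=O
Why: Ozonolysis with reductive work-up cleaves the only alkene to the α-aryloxy aldehyde, and the buffered low temperature should spare the acetal and the arene.

**Step 4**
Reactants: 5 monomethyl itaconate (4-methoxy-2-methylidene-4-oxobutanoic acid)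
Product: 6 (2S)-4-methoxy-2-methyl-4-oxobutanoic acid
Conditions: H2 (5 bar), [Rh(cod)(Et-DuPhos)]BF4 (0.2 mol %, ligand antipode that gives the 2S acid), MeOH, rt
Reagents that add atoms: none
Why: Rh–bisphospholane asymmetric hydrogenation of a chelating itaconate half-ester sets the future C7 centre by catalyst control.

**Step 5**
Reactants: 6 (2S)-4-methoxy-2-methyl-4-oxobutanoic acid
Product: 7 methyl (3S)-4-hydroxy-3-methylbutanoate
Conditions: BH3·SMe2 (1.1 equiv), THF, −10 °C → rt; MeOH quench, neutral work-up, used crude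
Reagents that add atoms: none
Why: Borane reduces the carboxylic acid chemoselectively in the presence of the methyl ester (acyloxyborane activation) without touching the stereocentre; acid-free handling avoids lactonisation.

**Step 6**
Reactants: 7 methyl (3S)-4-hydroxy-3-methylbutanoate
Product: 9 methyl (3S,4E)-3-methyl-6-oxooct-4-enoate, via methyl (3S)-3-methyl-4-oxobutanoate 8 (not isolated)
Conditions: Dess–Martin periodinane, CH2Cl2, 0 °C → rt; then Ph3P=CHC(O)Et, rt
Reagents that add atoms: 1-(triphenylphosphoranylidene)butan-2-one, CCC(=O)C=P(c1ccccc1)(c1ccccc1)c1ccccc1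
Why: Dess–Martin oxidation followed in the same flask by Wittig olefination with a stabilised ylide should give the E-enone without isolating the epimerisable α-branched aldehyde.

**Step 7**
Reactants: 4 2-[4-(5,5-dimethyl-1,3-dioxan-2-yl)-2-methoxyphenoxy]acetaldehyde; 9 methyl (3S,4E)-3-methyl-6-oxooct-4-enoate
Product: 11 methyl (3S)-3-{(1R,2R)-2-[4-(5,5-dimethyl-1,3-dioxan-2-yl)-2-methoxyphenoxy]-4-methyl-5-oxocyclohex-3-en-1-yl}butanoate, via methyl (3S,4R,5R)-5-[4-(5,5-dimethyl-1,3-dioxan-2-yl)-2-methoxyphenoxy]-3-methyl-6-oxo-4-(2-oxobutyl)hexanoate 10 (not isolated)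
Conditions: (S)-α,α-diphenylprolinol trimethylsilyl ether (20 mol %), ethyl 3,4-dihydroxybenzoate (20 mol %), 4 (1.5 equiv, slow addition), CHCl3, 4 °C → rt; then PhCO2H (0.3 equiv), 40 °C
Reagents that add atoms: none
Why: The (S)-diarylprolinol silyl ether converts 4 into its E-enamine, which adds through an acyclic synclinal transition state to the β-carbon (C6) of the hydrogen-bond-activated enone 9 to give the syn 1,5-keto aldehyde 10; iminium activation of the aldehyde then lets the enol of the ethyl ketone attack C2, and loss of water gives the C2=C3 double bond. The closest known reaction types are the amine-catalysed Michael addition of aldehydes to enones and nitroalkenes and the organocatalytic Robinson-type annulation. The one ring closed is the cyclohexenone, by a 6-(enolendo)-exo-trig aldol addition followed by E1cB dehydration. C6 is set by the catalyst (shielded enamine face combined with syn topicity, expected to override the weak bias of C7); C1 is set by the same enamine face and is additionally secured thermodynamically, because it is α to the aldehyde in 10 and γ to the enone carbonyl in 11 and can equilibrate to the trans-diequatorial arrangement. The step needs chemoselectivity (only the aldehyde forms an enamine; slow addition of 4 limits its self-aldol) and regioselectivity in the aldol (only attack by C3 gives a six-membered ring, attack by C5 would give a cyclobutane), both secured by the substrate.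

**Step 8**
Reactants: 11 methyl (3S)-3-{(1R,2R)-2-[4-(5,5-dimethyl-1,3-dioxan-2-yl)-2-methoxyphenoxy]-4-methyl-5-oxocyclohex-3-en-1-yl}butanoate
Product: 12 methyl (3S)-3-{(1R,2R,5R)-2-[4-(5,5-dimethyl-1,3-dioxan-2-yl)-2-methoxyphenoxy]-5-hydroxy-4-methylcyclohex-3-en-1-yl}butanoate
Conditions: NaBH4, CeCl3·7H2O, MeOH, −78 → −40 °C
Reagents that add atoms: none
Why: Luche 1,2-reduction with axial hydride delivery on the half-chair (both ring substituents pseudoequatorial) should give the equatorial C4 alcohol cis to the side chain, by analogy with the reduction of carvone to cis-carveol; ester and acetal are inert.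

**Step 9**
Reactants: 12 methyl (3S)-3-{(1R,2R,5R)-2-[4-(5,5-dimethyl-1,3-dioxan-2-yl)-2-methoxyphenoxy]-5-hydroxy-4-methylcyclohex-3-en-1-yl}butanoate
Product: 14 methyl (3S)-3-{(1R,2R,5S)-2-[4-(5,5-dimethyl-1,3-dioxan-2-yl)-2-methoxyphenoxy]-5-hydroxy-4-methylcyclohex-3-en-1-yl}butanoate, via (1S,4R,5R)-4-[4-(5,5-dimethyl-1,3-dioxan-2-yl)-2-methoxyphenoxy]-5-[(2S)-4-methoxy-4-oxobutan-2-yl]-2-methylcyclohex-2-en-1-yl 4-nitrobenzoate 13 (not isolated)
Conditions: PPh3, DIAD, 4-nitrobenzoic acid, THF, 0 °C → rt; then MeOH, K2CO3, rt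
Reagents that add atoms: 4-nitrobenzoic acid, OC(=O)c1ccc(cc1)[N+](=O)[O-] (its carboxyl oxygen becomes the C4 oxygen)
Why: Mitsunobu esterification proceeds with SN2 inversion at the allylic carbinol (the cis- to trans-carveol type of inversion), and methanolysis of the activated ester in the same flask should give the pseudoaxial C4 alcohol cis to the aryloxy group while the methyl ester stays a methyl ester.

**Step 10**
Reactants: 14 methyl (3S)-3-{(1R,2R,5S)-2-[4-(5,5-dimethyl-1,3-dioxan-2-yl)-2-methoxyphenoxy]-5-hydroxy-4-methylcyclohex-3-en-1-yl}butanoate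
Product: 16 (6S)-6-{(1R,2R,5S)-2-[4-(5,5-dimethyl-1,3-dioxan-2-yl)-2-methoxyphenoxy]-5-hydroxy-4-methylcyclohex-3-en-1-yl}-2-methylhept-2-en-4-one, via (3S)-3-{(1R,2R,5S)-2-[4-(5,5-dimethyl-1,3-dioxan-2-yl)-2-methoxyphenoxy]-5-hydroxy-4-methylcyclohex-3-en-1-yl}-N-methoxy-N-methylbutanamide 15 (not isolated)
Conditions: MeNH(OMe)·HCl, i-PrMgCl (excess), THF, −20 °C; then Me2C=CHMgBr, −20 → 0 °C; aq. NH4Cl
Reagents that add atoms: 2-methylprop-1-en-1-ylmagnesium bromide, CC(C)=C[Mg]Br (N,O-dimethylhydroxylamine hydrochloride, CNOC.Cl, contributes atoms only to the unisolated amide 15)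
Why: One-flask ester → Weinreb amide → ketone conversion, in which the chelated tetrahedral intermediate prevents over-addition and the free hydroxyl is carried as its magnesium alkoxide.

**Step 11**
Reactants: 16 (6S)-6-{(1R,2R,5S)-2-[4-(5,5-dimethyl-1,3-dioxan-2-yl)-2-methoxyphenoxy]-5-hydroxy-4-methylcyclohex-3-en-1-yl}-2-methylhept-2-en-4-one
Product: 17 4-({(1R,4S,6R)-4-hydroxy-3-methyl-6-[(2S)-6-methyl-4-oxohept-5-en-2-yl]cyclohex-2-en-1-yl}oxy)-3-methoxybenzaldehyde
Conditions: PPTS (20 mol %), acetone/H2O (10:1), 40 °C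
Reagents that add atoms: water, O
Why: The acetal of an electron-rich benzaldehyde hydrolyses under acid mild enough to leave the allylic aryl ether and allylic alcohol un-ionised.

**Step 12**
Reactants: 1 vanillin
Product: 18 (5E)-6-(4-hydroxy-3-methoxyphenyl)hex-5-ene-2,4-dione (feruloylacetone)
Conditions: pentane-2,4-dione (3 equiv), B2O3, B(OBu)3, n-BuNH2 (cat., slow addition), EtOAc, 70 °C; then 0.4 M HCl, 50 °C
Reagents that add atoms: pentane-2,4-dione, CC(=O)CC(C)=O
Why: In the boron chelate the central carbon of the diketone is blocked, so the amine-catalysed aldol condensation occurs at a terminal methyl, and the excess of diketone favours the mono-adduct.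

**Step 13**
Reactants: 17 4-({(1R,4S,6R)-4-hydroxy-3-methyl-6-[(2S)-6-methyl-4-oxohept-5-en-2-yl]cyclohex-2-en-1-yl}oxy)-3-methoxybenzaldehyde; 18 (5E)-6-(4-hydroxy-3-methoxyphenyl)hex-5-ene-2,4-dione
Product: 19 Bisabolocurcumin ether
Conditions: 18 (1.5 equiv), B2O3, B(OBu)3, n-BuNH2 (cat.), EtOAc, 60 °C; then 10% aq. AcOH, rt
Reagents that add atoms: none
Why: The boron chelate of 18 activates its remaining terminal methyl for aldol condensation with 17 (E1cB dehydration to the E-alkene), and the boron ester of the C4 hydroxyl should be released on the mildly acidic work-up.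

**Compound list**

1 | vanillin | COc1cc(C=O)ccc1O | starting material
2 | 3-methoxy-4-(prop-2-en-1-yloxy)benzaldehyde | COc1cc(C=O)ccc1OCC=C | intermediate
3 | 2-[3-methoxy-4-(prop-2-en-1-yloxy)phenyl]-5,5-dimethyl-1,3-dioxane | COc1cc(C2OCC(C)(C)CO2)ccc1OCC=C | intermediate
4 | 2-[4-(5,5-dimethyl-1,3-dioxan-2-yl)-2-methoxyphenoxy]acetaldehyde | COc1cc(C2OCC(C)(C)CO2)ccc1OCC=O | intermediate
5 | monomethyl itaconate (4-methoxy-2-methylidene-4-oxobutanoic acid) | C=C(CC(=O)OC)C(=O)O | starting material
6 | (2S)-4-methoxy-2-methyl-4-oxobutanoic acid | OC(=O)[C@@H](C)CC(=O)OC | intermediate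
7 | methyl (3S)-4-hydroxy-3-methylbutanoate | OC[C@@H](C)CC(=O)OC | intermediate
8 | methyl (3S)-3-methyl-4-oxobutanoate | O=C[C@@H](C)CC(=O)OC | intermediate
9 | methyl (3S,4E)-3-methyl-6-oxooct-4-enoate | CCC(=O)/C=C/[C@@H](C)CC(=O)OC | intermediate
10 | methyl (3S,4R,5R)-5-[4-(5,5-dimethyl-1,3-dioxan-2-yl)-2-methoxyphenoxy]-3-methyl-6-oxo-4-(2-oxobutyl)hexanoate | COc1cc(C2OCC(C)(C)CO2)ccc1O[C@@H](C=O)[C@H](CC(=O)CC)[C@@H](C)CC(=O)OC | intermediate
11 | methyl (3S)-3-{(1R,2R)-2-[4-(5,5-dimethyl-1,3-dioxan-2-yl)-2-methoxyphenoxy]-4-methyl-5-oxocyclohex-3-en-1-yl}butanoate | COc1cc(C2OCC(C)(C)CO2)ccc1O[C@H]3C=C(C)C(=O)C[C@@H]3[C@@H](C)CC(=O)OC | intermediate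
12 | methyl (3S)-3-{(1R,2R,5R)-2-[4-(5,5-dimethyl-1,3-dioxan-2-yl)-2-methoxyphenoxy]-5-hydroxy-4-methylcyclohex-3-en-1-yl}butanoate | COc1cc(C2OCC(C)(C)CO2)ccc1O[C@H]3C=C(C)[C@H](O)C[C@@H]3[C@@H](C)CC(=O)OC | intermediate
13 | (1S,4R,5R)-4-[4-(5,5-dimethyl-1,3-dioxan-2-yl)-2-methoxyphenoxy]-5-[(2S)-4-methoxy-4-oxobutan-2-yl]-2-methylcyclohex-2-en-1-yl 4-nitrobenzoate | COc1cc(C2OCC(C)(C)CO2)ccc1O[C@H]3C=C(C)[C@@H](OC(=O)c4ccc(cc4)[N+](=O)[O-])C[C@@H]3[C@@H](C)CC(=O)OC | intermediate
14 | methyl (3S)-3-{(1R,2R,5S)-2-[4-(5,5-dimethyl-1,3-dioxan-2-yl)-2-methoxyphenoxy]-5-hydroxy-4-methylcyclohex-3-en-1-yl}butanoate | COc1cc(C2OCC(C)(C)CO2)ccc1O[C@H]3C=C(C)[C@@H](O)C[C@@H]3[C@@H](C)CC(=O)OC | intermediate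
15 | (3S)-3-{(1R,2R,5S)-2-[4-(5,5-dimethyl-1,3-dioxan-2-yl)-2-methoxyphenoxy]-5-hydroxy-4-methylcyclohex-3-en-1-yl}-N-methoxy-N-methylbutanamide | COc1cc(C2OCC(C)(C)CO2)ccc1O[C@H]3C=C(C)[C@@H](O)C[C@@H]3[C@@H](C)CC(=O)N(C)OC | intermediate
16 | (6S)-6-{(1R,2R,5S)-2-[4-(5,5-dimethyl-1,3-dioxan-2-yl)-2-methoxyphenoxy]-5-hydroxy-4-methylcyclohex-3-en-1-yl}-2-methylhept-2-en-4-one | COc1cc(C2OCC(C)(C)CO2)ccc1O[C@H]3C=C(C)[C@@H](O)C[C@@H]3[C@@H](C)CC(=O)C=C(C)C | intermediate
17 | 4-({(1R,4S,6R)-4-hydroxy-3-methyl-6-[(2S)-6-methyl-4-oxohept-5-en-2-yl]cyclohex-2-en-1-yl}oxy)-3-methoxybenzaldehyde | COc1cc(C=O)ccc1O[C@H]3C=C(C)[C@@H](O)C[C@@H]3[C@@H](C)CC(=O)C=C(C)C | intermediate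
18 | (5E)-6-(4-hydroxy-3-methoxyphenyl)hex-5-ene-2,4-dione (feruloylacetone) | COc1cc(/C=C/C(=O)CC(C)=O)ccc1O | intermediate
19 | Bisabolocurcumin ether | COc1cc(/C=C/C(=O)/C=C(O)/C=C/c2ccc(O[C@H]3C=C(C)[C@@H](O)C[C@@H]3[C@@H](C)CC(=O)C=C(C)C)c(OC)c2)ccc1O | target

**Totals**

Total step count: 13. Longest linear sequence: 9 steps (steps 4, 5, 6, 7, 8, 9, 10, 11, 13; the branch through steps 1–3 is equally long).

**Steps most likely to fail**

Step 7. What may go wrong: the enamine of 4 may add too slowly to the β-branched, unactivated enone, so that self-aldol of 4 takes over; the Michael addition may proceed with the wrong relative topicity at C6; or C7 may erode through dienamine formation from 9. Fallback (stoichiometric enamine annulation with diastereomer separation in place of catalyst control): the route sets out from 4 and 9. Aldehyde 4 is condensed with pyrrolidine (MgSO4, toluene, 0 °C) to 1-{(E)-2-[4-(5,5-dimethyl-1,3-dioxan-2-yl)-2-methoxyphenoxy]ethenyl}pyrrolidine F1, which is heated with 9 (MeCN, 60–80 °C) in a Stork-type Michael addition. Buffered hydrolysis (AcOH/NaOAc/H2O) to 10 and ring closure in the same flask should give the two thermodynamic trans ring diastereomers, 11 and methyl (3S)-3-{(1S,2S)-2-[4-(5,5-dimethyl-1,3-dioxan-2-yl)-2-methoxyphenoxy]-4-methyl-5-oxocyclohex-3-en-1-yl}butanoate F2. Because C7 is fixed they are diastereomers and are separated by chromatography; the route is rejoined at 11.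

Step 9. What may go wrong: SN2′ attack of the carboxylate, elimination to a cyclohexadiene, or ionisation of the allylic oxyphosphonium intermediate with loss of inversion fidelity. Fallback (reagent-controlled reduction in place of invertive substitution): setting out from enone 11, reduction with (R)-2-methyl-CBS-oxazaborolidine and catecholborane (toluene, −78 °C), with the enone π-system acting as the large group, should deliver the 5S alcohol directly. This bypasses 12 and 13 and rejoins the route at 14.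

Step 13. What may go wrong: acid-promoted ionisation and aromatisation of the cis-1,4-dioxygenated cyclohexene while the boron chelate is hydrolysed, or amine addition to the side-chain enone at 60 °C. Fallback (kinetic aldol addition of a preformed polyanion and separate base-mediated dehydration, without boron or acid): the route sets out from 17 and 18. Diketone 18 is converted into its trilithium salt (LDA, 3.2 equiv, THF, −78 °C) and treated with the lithium alkoxide of 17 (LiHMDS, 1 equiv). This should give (1E)-7-hydroxy-1-(4-hydroxy-3-methoxyphenyl)-7-[4-({(1R,4S,6R)-4-hydroxy-3-methyl-6-[(2S)-6-methyl-4-oxohept-5-en-2-yl]cyclohex-2-en-1-yl}oxy)-3-methoxyphenyl]hept-1-ene-3,5-dione F3 (both carbinol epimers). E1cB dehydration of F3 with catalytic piperidinium acetate (EtOAc, 50 °C) rejoins the route at 19.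

**Further compounds**

F1 | step 7 | 1-{(E)-2-[4-(5,5-dimethyl-1,3-dioxan-2-yl)-2-methoxyphenoxy]ethenyl}pyrrolidine | COc1cc(C2OCC(C)(C)CO2)ccc1O/C=C/N3CCCC3
F2 | step 7 | methyl (3S)-3-{(1S,2S)-2-[4-(5,5-dimethyl-1,3-dioxan-2-yl)-2-methoxyphenoxy]-4-methyl-5-oxocyclohex-3-en-1-yl}butanoate | COc1cc(C2OCC(C)(C)CO2)ccc1O[C@@H]3C=C(C)C(=O)C[C@H]3[C@@H](C)CC(=O)OC
F0 | step 9 | none | none
F3 | step 13 | (1E)-7-hydroxy-1-(4-hydroxy-3-methoxyphenyl)-7-[4-({(1R,4S,6R)-4-hydroxy-3-methyl-6-[(2S)-6-methyl-4-oxohept-5-en-2-yl]cyclohex-2-en-1-yl}oxy)-3-methoxyphenyl]hept-1-ene-3,5-dione | COc1cc(/C=C/C(=O)CC(=O)CC(O)c2ccc(O[C@H]3C=C(C)[C@@H](O)C[C@@H]3[C@@H](C)CC(=O)C=C(C)C)c(OC)c2)ccc1O
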